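**Retrosynthetic overview**

1. Target acid ⇐ methyl ester (saponification) ⇐ C5–C6 bond made by adding the (E)-alkenylalane of the side chain to a dioxolanyl peroxycarbenium ion generated from a silyl peroxyketal.
2. Acrylate arm ⇐ cross-metathesis of the C3 vinyl group with methyl acrylate, done before the side chain (which carries a metathesis-active alkene) is attached.
3. Key step and only heterocycle: O2 ring expansion of a 1-siloxy-2-vinylcyclopropane to the 1,2-dioxolane under a chiral thiyl-radical catalyst. It sets C3; the O2-capture carbon becomes the ketal carbon that is ionised later, so its configuration does not matter.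
4. Vinylcyclopropane ⇐ Simmons–Smith on a 2-siloxydiene ⇐ β,γ-unsaturated ketone ⇐ pentenyl Grignard + Weinreb amide. Ring order: cyclopropane, then 1,2-dioxolane.
5. Side chain ⇐ terminal alkyne ⇐ methyl ketone ⇐ Rh/BINAP conjugate addition of butenylboronic acid to hexenone (sets the remote stereocentre).

Target configuration as read from the SMILES: (3S,5R) on the dioxolane (3,5-diethyl cis), 4R in the side chain, all three alkenes E.

Assumption: 1, 2, 8, 10 and 11 are bought, and for the two chiral catalysts (steps 4 and 6) the antipode that gives the stated configuration is used after a pilot run confirms the sense of induction.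

**Route**

Step 1
Reactants: 1 (2E)-1-bromopent-2-ene; 2 N-methoxy-N-methylpropanamide
Product: 4 (±)-4-ethylhex-5-en-3-one, via pentenylmagnesium bromide 3 (not isolated)
Conditions: Mg, Et2O, 0 °C; then 2, THF, −78 → 0 °C; cold 1 M HCl
Reagents that add atoms: none
Why: Allylic Grignard addition to a Weinreb amide goes through γ-attack (SE2′) and a chelated tetrahedral intermediate that stops at the ketone, giving the α-branched β,γ-unsaturated ketone; its stereocentre is racemic and is removed in step 2.

Step 2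
Reactants: 4 (±)-4-ethylhex-5-en-3-one
Product: 5 tert-butyl[(4-ethylhexa-3,5-dien-3-yl)oxy]dimethylsilane (3E/3Z mixture)
Conditions: TBSOTf, Et3N, CH2Cl2, 0 °C
Reagents that add atoms: tert-butyldimethylsilyl triflate, CC(C)(C)[Si](C)(C)OS(=O)(=O)C(F)(F)F
Why: Soft enolisation removes the doubly activated (α-keto and allylic) C4–H and gives the conjugated 2-siloxydiene (silyl dienol ether formation); no stereocentre is involved.

Step 3
Reactants: 5 tert-butyl[(4-ethylhexa-3,5-dien-3-yl)oxy]dimethylsilane
Product: 6 tert-butyl[(1,2-diethyl-2-ethenylcyclopropyl)oxy]dimethylsilane (racemic, both diastereomers)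
Conditions: Et2Zn (1.5 equiv), CH2I2 (1.5 equiv), CH2Cl2, 0 °C → rt
Reagents that add atoms: diiodomethane, ICI
Why: The electrophilic zinc carbenoid (Furukawa-modified Simmons–Smith cyclopropanation) selects the electron-rich silyl enol ether C=C over the terminal vinyl group; both ring stereocentres are destroyed in step 4, so the isomer mixture is used as such.

Step 4
Reactants: 6 tert-butyl[(1,2-diethyl-2-ethenylcyclopropyl)oxy]dimethylsilane
Product: 7 (5S)-3-{[tert-butyl(dimethyl)silyl]oxy}-3,5-diethyl-5-ethenyl-1,2-dioxolane (both C3 epimers)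
Conditions: O2 (1 atm), chiral disulfide (Ar*S)2 (5 mol %; Ar*SH = 2′-methoxy-3,3′-bis(2,4,6-triisopropylphenyl)-1,1′-binaphthalene-2-thiol; antipode chosen for the 5S configuration of 7), 390 nm LED, PhCF3, −20 °C
Reagents that add atoms: dioxygen, O=O
Why: Proposed new method: an enantioselective, thiyl-radical-catalysed aerobic ring expansion (cyclopropane → 1,2-dioxolane; a radical chain, not pericyclic) in which Ar*S• adds to the vinyl CH2, the cyclopropylcarbinyl radical opens towards the siloxy carbon, the α-siloxy radical captures O2, and the peroxyl radical closes 5-exo onto the ethyl-bearing alkene carbon inside the chiral pocket of the sulfur substituent before β-scission returns Ar*S• and the vinyl group; the stereocentre made in the uncontrolled O2 capture is the ketal carbon that is ionised in step 8, so only the cyclisation step needs catalyst control, and that step sets the S quaternary centre; closest known reaction types are the racemic PhS•-catalysed vinylcyclopropane oxygenation to 1,2-dioxolanes (Feldman oxygenation) and chiral thiyl-radical-catalysed vinylcyclopropane–alkene cyclisations.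

Step 5
Reactants: 7 (5S)-3-{[tert-butyl(dimethyl)silyl]oxy}-3,5-diethyl-5-ethenyl-1,2-dioxolane; 8 methyl acrylate
Product: 9 methyl (2E)-3-[(3S)-5-{[tert-butyl(dimethyl)silyl]oxy}-3,5-diethyl-1,2-dioxolan-3-yl]prop-2-enoate (both C5 epimers)
Conditions: Hoveyda–Grubbs II (5 mol %), 8 (5 equiv), CH2Cl2, 40 °C
Reagents that add atoms: none
Why: Olefin cross-metathesis between a hindered vinyl group on a fully substituted carbon (which cannot homodimerise) and an acrylate gives the (E)-enoate selectively; the stereocentre is not touched and dialkyl peroxides tolerate Ru carbenes.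

Step 6
Reactants: 10 (3E)-hex-3-en-2-one; 11 (1E)-but-1-en-1-ylboronic acid
Product: 12 (4R,5E)-4-ethyloct-5-en-2-one
Conditions: [Rh(OH)((S)-BINAP)]2 (3 mol % Rh), 11 (2.5 equiv), dioxane/H2O 10:1, 35 °C
Reagents that add atoms: none
Why: Hayashi–Miyaura Rh(I)/BINAP 1,4-addition of an alkenylboronic acid to an acyclic (E)-enone; with (S)-BINAP the alkenyl–Rh species inserts the enone on its αsi face, which gives 4R, and the E geometry of the transferred butenyl group is retained.

Step 7
Reactants: 12 (4R,5E)-4-ethyloct-5-en-2-one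
Product: 14 (4R,5E)-4-ethyloct-5-en-1-yne, via enol phosphate 13 (not isolated)
Conditions: LDA (1.05 equiv), THF, −78 °C; ClP(O)(OEt)2; LDA (2.3 equiv), −78 °C → rt; H2O
Reagents that add atoms: none
Why: Kinetic deprotonation at the methyl group, O-phosphorylation and LDA-induced β-elimination (Negishi methyl ketone → terminal alkyne protocol) give the alkyne; the C4 stereocentre is not acidic and is retained.

Step 8
Reactants: 14 (4R,5E)-4-ethyloct-5-en-1-yne; 9 methyl (2E)-3-[(3S)-5-{[tert-butyl(dimethyl)silyl]oxy}-3,5-diethyl-1,2-dioxolan-3-yl]prop-2-enoate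
Product: 16 methyl (2E)-3-[(3S,5R)-3,5-diethyl-5-[(1E,4R,5E)-4-ethyl-2-methylocta-1,5-dien-1-yl]-1,2-dioxolan-3-yl]prop-2-enoate, via alkenylalane 15 (not isolated)
Conditions: 14 (1.3 equiv), Me3Al (2 equiv), Cp2ZrCl2 (10 mol %), CH2Cl2, 0 °C → rt; excess Me3Al removed in vacuo; then 9, TMSOTf (10 mol %), CH2Cl2, −78 → −40 °C; Rochelle salt work-up; chromatography
Reagents that add atoms: trimethylaluminium, C[Al](C)C
Why: Proposed new method: alkenyl transfer from an alkenylalane to a 1,2-dioxolan-3-ylium (peroxycarbenium) ion, in which Zr-catalysed syn-carboalumination gives the (E)-alkenylalane (>98 % E), the Lewis-acidic alane with catalytic TMSOTf ionises the silyl peroxyketal (both epimers give the same cation), and the alkenyl–Al carbon attacks by ipso SE2 with retention of alkene geometry faster than methyl transfer; attack is expected on the envelope face syn to the pseudoaxial, π-donating acrylate arm with ethyl pseudo-equatorial, which gives the cis-3,5-diethyl (5R) isomer (estimated dr about 3:1, the 5S epimer being removed by chromatography); closest known reaction types are the Lewis acid-mediated substitution of 3-alkoxy-1,2-dioxolanes by allylsilanes and silyl enol ethers and the reaction of alkenylalanes with α-halo ethers and other oxocarbenium precursors.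

Step 9
Reactants: 16 methyl (2E)-3-[(3S,5R)-3,5-diethyl-5-[(1E,4R,5E)-4-ethyl-2-methylocta-1,5-dien-1-yl]-1,2-dioxolan-3-yl]prop-2-enoate
Product: 17 (2E)-3-[(3S,5R)-3,5-diethyl-5-[(1E,4R,5E)-4-ethyl-2-methylocta-1,5-dien-1-yl]-1,2-dioxolan-3-yl]prop-2-enoic acid (CNP0249416.2)
Conditions: LiOH·H2O, THF/MeOH/H2O, 0 °C → rt; 1 M HCl to pH 4 at 0 °C
Reagents that add atoms: lithium hydroxide, [Li+].[OH-]
Why: Ester saponification (BAc2); the dioxolane has no hydrogen on C3 or C5, so base-induced Kornblum–DeLaMare cleavage is not possible and the peroxide, the alkenes and all three stereocentres survive.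

**Compound list**

1 | (2E)-1-bromopent-2-ene | CC/C=C/CBr | starting material
2 | N-methoxy-N-methylpropanamide | CCC(=O)N(C)OC | starting material
3 | (2E)-pent-2-en-1-ylmagnesium bromide | CC/C=C/C[Mg]Br | intermediate (not isolated)
4 | (±)-4-ethylhex-5-en-3-one | CCC(=O)C(CC)C=C | intermediate
5 | tert-butyl[(4-ethylhexa-3,5-dien-3-yl)oxy]dimethylsilane (3E/3Z mixture) | CCC(O[Si](C)(C)C(C)(C)C)=C(CC)C=C | intermediate
6 | tert-butyl[(1,2-diethyl-2-ethenylcyclopropyl)oxy]dimethylsilane (racemic, both diastereomers) | CCC1(O[Si](C)(C)C(C)(C)C)CC1(CC)C=C | intermediate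
7 | (5S)-3-{[tert-butyl(dimethyl)silyl]oxy}-3,5-diethyl-5-ethenyl-1,2-dioxolane (both C3 epimers) | CCC1(O[Si](C)(C)C(C)(C)C)C[C@](C=C)(CC)OO1 | intermediate
8 | methyl acrylate | C=CC(=O)OC | starting material
9 | methyl (2E)-3-[(3S)-5-{[tert-butyl(dimethyl)silyl]oxy}-3,5-diethyl-1,2-dioxolan-3-yl]prop-2-enoate (both C5 epimers) | CCC1(O[Si](C)(C)C(C)(C)C)C[C@](/C=C/C(=O)OC)(CC)OO1 | intermediate
10 | (3E)-hex-3-en-2-one | CC/C=C/C(C)=O | starting material
11 | (1E)-but-1-en-1-ylboronic acid | CC/C=C/B(O)O | starting material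
12 | (4R,5E)-4-ethyloct-5-en-2-one | CC/C=C/[C@H](CC)CC(C)=O | intermediate
13 | diethyl (4R,5E)-4-ethylocta-1,5-dien-2-yl phosphate | CC/C=C/[C@H](CC)CC(=C)OP(=O)(OCC)OCC | intermediate (not isolated)
14 | (4R,5E)-4-ethyloct-5-en-1-yne | CC/C=C/[C@H](CC)CC#C | intermediate
15 | [(1E,4R,5E)-4-ethyl-2-methylocta-1,5-dien-1-yl]dimethylalane | CC/C=C/[C@H](CC)C/C(C)=C/[Al](C)C | intermediate (not isolated)
16 | methyl (2E)-3-[(3S,5R)-3,5-diethyl-5-[(1E,4R,5E)-4-ethyl-2-methylocta-1,5-dien-1-yl]-1,2-dioxolan-3-yl]prop-2-enoate | CC/C=C/[C@H](CC)C/C(C)=C/[C@@]1(CC)C[C@](/C=C/C(=O)OC)(CC)OO1 | intermediate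
17 | (2E)-3-[(3S,5R)-3,5-diethyl-5-[(1E,4R,5E)-4-ethyl-2-methylocta-1,5-dien-1-yl]-1,2-dioxolan-3-yl]prop-2-enoic acid | CC/C=C/[C@H](CC)C/C(C)=C/[C@@]1(CC)C[C@](/C=C/C(=O)O)(CC)OO1 | target

**Step count and risk**

Total steps: 9. Longest linear sequence: 7 (steps 1, 2, 3, 4, 5, 8, 9); the side chain (steps 6 and 7) joins at step 8.

The three steps most likely to fail:

Step 4 (proposed new method). The chiral thiyl radical may give low ee, and the α-siloxy peroxyl radical may fragment instead of cyclising. Fallback with known chemistry, setting out from 6 and coming back at 9: the ring expansion is run under the established achiral conditions for vinylcyclopropane oxygenation (PhSSPh 10 mol %, AIBN, O2, hν, MeCN, 0 °C) to give the racemic vinyl dioxolane F1. F1 is taken through the cross-metathesis of step 5 to the racemic acrylate F2, which is UV-active. F2 is resolved by preparative chiral-phase SFC into 9 and its (3R)-enantiomer F3, which is discarded.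

Step 5. The vinyl group sits on a fully substituted carbon next to a peroxide, so turnover may be low or the Ru catalyst may be consumed. Fallback setting out from 7 and coming back at 9: ozonolysis (O3, CH2Cl2, −78 °C; Me2S) gives the aldehyde (3S)-5-{[tert-butyl(dimethyl)silyl]oxy}-3,5-diethyl-1,2-dioxolane-3-carbaldehyde F4, which cannot epimerise. E-selective Wittig olefination with Ph3P=CHCO2Me (CH2Cl2, rt) then gives 9.

Step 8 (proposed new method). The alane may transfer methyl, attack the O–O bond, or give poor cis/trans selectivity. Fallback with known chemistry, setting out from 9 and 12 and coming back at 16: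
- 9 is allylated under the established conditions for alkoxydioxolanes (allyltrimethylsilane, SnCl4, CH2Cl2, −78 °C) and the cis isomer is separated to give the allyl dioxolane F5.
- Ru–H isomerisation (RuHCl(CO)(PPh3)3, toluene, 60 °C) gives the (E)-propenyl dioxolane F6.
- Ozonolysis of the electron-rich propenyl group only (O3, CH2Cl2, −78 °C, indicator end point; Me2S) gives the aldehyde F7.
- Ramirez olefination (CBr4, PPh3, CH2Cl2, 0 °C) gives the 1,1-dibromoalkene F8.
- In parallel, iodoform cleavage of 12 (I2, NaOH, dioxane/H2O) gives (3R,4E)-3-ethylhept-4-enoic acid F9.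
- Iododecarboxylation (PhI(OAc)2, I2, hν) gives (3S,4E)-3-(iodomethyl)hept-4-ene F10.
- Zinc insertion (Zn, LiCl, THF) gives the alkylzinc iodide F11.
- Pd-catalysed trans-selective monoalkylation of F8 with F11 (PdCl2(DPEphos), THF) gives the (Z)-bromoalkene F12.
- Methylation with retention (Me2Zn, Pd(t-Bu3P)2) gives 16 with the E-trisubstituted alkene.

**Further compounds**

F1 | step 4 | racemic 3-{[tert-butyl(dimethyl)silyl]oxy}-3,5-diethyl-5-ethenyl-1,2-dioxolane | CCC1(O[Si](C)(C)C(C)(C)C)CC(C=C)(CC)OO1
F2 | step 4 | racemic methyl (2E)-3-[5-{[tert-butyl(dimethyl)silyl]oxy}-3,5-diethyl-1,2-dioxolan-3-yl]prop-2-enoate | CCC1(O[Si](C)(C)C(C)(C)C)CC(/C=C/C(=O)OC)(CC)OO1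
F3 | step 4 | methyl (2E)-3-[(3R)-5-{[tert-butyl(dimethyl)silyl]oxy}-3,5-diethyl-1,2-dioxolan-3-yl]prop-2-enoate | CCC1(O[Si](C)(C)C(C)(C)C)C[C@@](/C=C/C(=O)OC)(CC)OO1
F4 | step 5 | (3S)-5-{[tert-butyl(dimethyl)silyl]oxy}-3,5-diethyl-1,2-dioxolane-3-carbaldehyde | CCC1(O[Si](C)(C)C(C)(C)C)C[C@](C=O)(CC)OO1
F5 | step 8 | methyl (2E)-3-[(3S,5S)-3,5-diethyl-5-(prop-2-en-1-yl)-1,2-dioxolan-3-yl]prop-2-enoate | C=CC[C@@]1(CC)C[C@](/C=C/C(=O)OC)(CC)OO1
F6 | step 8 | methyl (2E)-3-[(3S,5R)-3,5-diethyl-5-[(1E)-prop-1-en-1-yl]-1,2-dioxolan-3-yl]prop-2-enoate | C/C=C/[C@@]1(CC)C[C@](/C=C/C(=O)OC)(CC)OO1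
F7 | step 8 | methyl (2E)-3-[(3S,5R)-3,5-diethyl-5-formyl-1,2-dioxolan-3-yl]prop-2-enoate | O=C[C@@]1(CC)C[C@](/C=C/C(=O)OC)(CC)OO1
F8 | step 8 | methyl (2E)-3-[(3S,5R)-5-(2,2-dibromoethenyl)-3,5-diethyl-1,2-dioxolan-3-yl]prop-2-enoate | BrC(Br)=C[C@@]1(CC)C[C@](/C=C/C(=O)OC)(CC)OO1
F9 | step 8 | (3R,4E)-3-ethylhept-4-enoic acid | CC/C=C/[C@H](CC)CC(=O)O
F10 | step 8 | (3S,4E)-3-(iodomethyl)hept-4-ene | CC/C=C/[C@H](CC)CI
F11 | step 8 | [(2S,3E)-2-ethylhex-3-en-1-yl](iodo)zinc | CC/C=C/[C@H](CC)C[Zn]I
F12 | step 8 | methyl (2E)-3-[(3S,5R)-5-[(1Z,4R,5E)-2-bromo-4-ethylocta-1,5-dien-1-yl]-3,5-diethyl-1,2-dioxolan-3-yl]prop-2-enoate | CC/C=C/[C@H](CC)C/C(Br)=C/[C@@]1(CC)C[C@](/C=C/C(=O)OC)(CC)OO1
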